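Ring C is cut at O1–C2, at the C3–O bond and at C2–C3 (the chalcone Cα=Cβ bond). This gives a ring A acetophenone that already carries the C8 prenyl group and a ring B benzaldehyde.
Ring B is cut at C4'–C5' and C5'–C6'. The neighbouring oxygens on C4' and C5' are read as an alkoxycarbene carbon joined to a carbonyl ligand of chromium, C6'–H as the terminal CH2 of a diene, and C1' keeps a CH2O handle.
The prenyl pair on C2' and C3' is read as a cis-tetrasubstituted alkene, obtained by syn 1,2-difunctionalisation of symmetric diprenylacetylene (cuts at C1'–C2' and C3'–C4').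
Forward: the acyclic dienylcarbene complex closes ring B first, ring A comes from phloroacetophenone, an aldol condensation joins the halves, and ring C closes last.
The target has no stereocentre. The only stereochemical element is the Z geometry of the future C2'=C3' bond, set by syn diboration and carried through stereoretentive coupling, iodination and lithiation.

Key step: step 7

Remark: flavonoid numbering is used (ring A C5–C8, ring C O1–C4, ring B primed). Prenyl = 3-methylbut-2-enyl, MOM = methoxymethyl, TIPS = triisopropylsilyl, pin = pinacolato. The C1' handle is assumed to be best carried as a TIPS ether.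

Step 1
Reactants: 1 acetylene; 2 prenyl bromide (1-bromo-3-methylbut-2-ene, 2 equiv)
Product: 4 diprenylacetylene (2,9-dimethyldeca-2,8-dien-5-yne), via ethynediylbis(magnesium bromide) 3 (not isolated)
Conditions: EtMgBr (2 equiv), THF, 0 to 50 °C; then CuCl (10 mol %), 2, THF, 0 to 50 °C
Reagents that add atoms: ethylmagnesium bromide, CC[Mg]Br (supplies the MgBr groups of 3 only; none of its atoms stay in 4)
Why: Copper-catalysed allylic substitution of an alkynyl Grignard reagent at the primary carbon of prenyl bromide is a standard route to skipped 1,4-enynes, and the symmetric product removes any regiochemical question from later additions to the triple bond.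

Step 2
Reactants: 4 diprenylacetylene
Product: 5 (5Z)-2,9-dimethyl-5,6-bis(4,4,5,5-tetramethyl-1,3,2-dioxaborolan-2-yl)deca-2,5,8-triene
Conditions: B2pin2 (1.05 equiv), Pt(PPh3)4 (3 mol %), DMF, 80 °C
Reagents that add atoms: bis(pinacolato)diboron, CC1(C)OB(OC1(C)C)B1OC(C)(C)C(C)(C)O1
Why: Platinum-catalysed alkyne diboration adds the boron–boron bond syn and reacts with alkynes only, so the trisubstituted prenyl alkenes are left alone and the cis-diboryl (Z) geometry needed for ring closure is fixed here.

Step 3
Reactants: 6 2-bromoprop-2-en-1-ol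
Product: 7 (2-bromoprop-2-enyloxy)triisopropylsilane
Conditions: TIPSCl, imidazole, CH2Cl2, 0 °C to rt
Reagents that add atoms: chlorotriisopropylsilane, CC(C)[Si](Cl)(C(C)C)C(C)C
Why: Standard imidazole-promoted silylation, with the bulky TIPS group chosen so that no 1,5 oxygen-to-carbon silyl shift (retro-Brook type) can occur in the dienyllithium of step 6.

Step 4
Reactants: 5 cis-diborylalkene (1.2 equiv); 7 bromoallyl TIPS ether
Product: 8 {[(3E)-7-methyl-2-methylidene-3-prenyl-4-(4,4,5,5-tetramethyl-1,3,2-dioxaborolan-2-yl)octa-3,6-dienyl]oxy}triisopropylsilane (boron cis to the methylidene-bearing carbon)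
Conditions: PdCl2(dppf) (5 mol %), aq KOH, DME, rt to 50 °C
Reagents that add atoms: none
Why: Stereoretentive Suzuki–Miyaura coupling, in which a cis-diborylalkene couples only once with a limiting amount of halide because the surviving boronate is then flanked by the new branched alkenyl group and transmetalates much more slowly.

Step 5
Reactants: 8 dienylboronate
Product: 9 {[(3Z)-4-iodo-7-methyl-2-methylidene-3-prenylocta-3,6-dienyl]oxy}triisopropylsilane (iodine cis to the methylidene-bearing carbon)
Conditions: aq NaOH, THF, 0 °C; then I2, THF, 0 °C, dark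
Reagents that add atoms: iodine, [I][I]
Why: Base-promoted iododeboronation of an alkenylboronate (hydroxide ate complex, then iodine) replaces boron by iodine with retention of geometry, and the ate complex is far more nucleophilic than the isolated prenyl alkenes.

Step 6
Reactants: 9 dienyl iodide; 10 chromium hexacarbonyl
Product: 13 pentacarbonyl[(2Z)-1-methoxy-2,3-diprenyl-4-(triisopropylsilyloxymethyl)penta-2,4-dienylidene]chromium, via dienyllithium 11 (not isolated), via lithium acylchromate 12 (not isolated)
Conditions: t-BuLi (2 equiv), Et2O, −78 °C; Cr(CO)6, Et2O–THF, −78 to 0 °C; MeOTf, CH2Cl2, 0 °C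
Reagents that add atoms: tert-butyllithium, [Li]C(C)(C)C (lithium of 11 and 12 only); methyl trifluoromethanesulfonate, COS(=O)(=O)C(F)(F)F (the O-methyl group of 13)
Why: Fischer carbene synthesis, in which lithium–iodine exchange at −78 °C outruns any deprotonation and keeps the alkene geometry, the alkenyllithium adds to a carbonyl ligand of Cr(CO)6, and the hard electrophile MeOTf methylates the acylchromate on oxygen.

Step 7
Reactants: 13 dienyl(methoxy)carbene chromium complex
Product: 16 2-methoxy-3,4-diprenyl-5-(triisopropylsilyloxymethyl)phenol, via chromium-bound dienylketene 14 (not isolated), via cyclohexadienone 15 (not isolated)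
Conditions: hν (450 W Hg lamp, Pyrex), CO (1 atm), THF, rt; then brief exposure to air, filtration
Reagents that add atoms: none
Why: Irradiation into the metal-to-ligand charge-transfer band moves one cis carbonyl ligand onto the carbene carbon, which forms C4'–C5' and gives the chromium-bound dienylketene 14; this is the known photochemical benzannulation of dienyl(alkoxy)carbene chromium complexes to ortho-alkoxyphenols, a relative of the closing stages of the Dötz benzannulation. Ring B closes by a six-electron disrotatory electrocyclisation of 14, in which the ketene carbon C5' bonds to the terminal methylidene carbon C6' to give dienone 15, and enolisation of 15 delivers the phenol with OMe on C4' and OH on C5'. No stereocentre is created. The step needs the ketene and the methylidene group on the same side of the C2'=C3' alkene, which the Z geometry of 13 secures, and the two prenyl groups on that alkene press the reacting termini towards each other. It also needs the ketene to choose the conjugated diene terminus over the prenyl alkenes, and a [2+2] addition to either prenyl group would build a strained bicycle whereas the electrocyclisation leads to an arene. The CO atmosphere takes up the Cr(CO)4 fragment as Cr(CO)6 and so keeps the metal from binding the new arene or the alkenes.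

Step 8
Reactants: 16 methoxyphenol
Product: 18 3,4-diprenyl-5-(triisopropylsilyloxymethyl)benzene-1,2-diol, via ortho-quinone 17 (not isolated)
Conditions: IBX (1.1 equiv), THF, rt, dark; then aq Na2S2O4
Reagents that add atoms: IBX (2-iodoxybenzoic acid, one oxygen), O=C1OI(=O)(O)c2ccccc12
Why: IBX oxidative demethylation of a 2-methoxyphenol, in which the phenol binds pentavalent iodine, oxygen is delivered to the methoxy-bearing ortho carbon, methanol leaves to give the ortho-quinone, and dithionite reduces it in the same flask before the C3' prenyl group can tautomerise into a quinone methide.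

Step 9
Reactants: 18 catechol
Product: 19 {[4,5-bis(methoxymethoxy)-2,3-diprenylphenyl]methoxy}triisopropylsilane
Conditions: MOMCl (3 equiv), i-Pr2NEt, CH2Cl2, 0 °C to rt
Reagents that add atoms: chloromethyl methyl ether, COCCl
Why: Standard O-alkylation of phenols with MOMCl and a hindered amine gives acetal ethers that survive fluoride, MnO2, KOH and alkaline H2O2 and leave together with the ring A MOM groups at the end.

Step 10
Reactants: 19 TIPS ether
Product: 20 [4,5-bis(methoxymethoxy)-2,3-diprenylphenyl]methanol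
Conditions: Bu4NF, THF, 0 °C to rt
Reagents that add atoms: none
Why: Fluoride-driven cleavage of the silicon–oxygen bond is selective for the silyl ether, since MOM ethers and alkenes do not react with Bu4NF.

Step 11
Reactants: 20 benzylic alcohol
Product: 21 4,5-bis(methoxymethoxy)-2,3-diprenylbenzaldehyde
Conditions: activated MnO2, CH2Cl2, rt
Reagents that add atoms: none
Why: Activated MnO2 oxidises benzylic alcohols to aldehydes without over-oxidation and leaves isolated trisubstituted alkenes and acetals untouched.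

Step 12
Reactants: 22 2,4,6-trihydroxyacetophenone; 2 prenyl bromide (1 equiv)
Product: 23 1-(2,4,6-trihydroxy-3-prenylphenyl)ethanone
Conditions: DBU (1 equiv), THF, 0 °C to rt
Reagents that add atoms: none
Why: C-alkylation of the ambident phloroglucinol-type phenolate, in which the soft allylic bromide attacks the very nucleophilic ring carbon, C3 and C5 are equivalent, and one equivalent of bromide limits double prenylation.

Step 13
Reactants: 23 prenylphloroacetophenone
Product: 24 1-[2-hydroxy-4,6-bis(methoxymethoxy)-3-prenylphenyl]ethanone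
Conditions: MOMCl (2.1 equiv), i-Pr2NEt, CH2Cl2, 0 °C
Reagents that add atoms: chloromethyl methyl ether, COCCl
Why: Selective MOM ether formation, in which the unchelated 4-OH reacts first and the open 6-OH reacts before the 2-OH wedged between acetyl and prenyl, so the hydroxyl left free is the one that must become O1 next to C8.

Step 14
Reactants: 21 ring B aldehyde; 24 ring A acetophenone
Product: 25 (E)-3-[4,5-bis(methoxymethoxy)-2,3-diprenylphenyl]-1-[2-hydroxy-4,6-bis(methoxymethoxy)-3-prenylphenyl]prop-2-en-1-one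
Conditions: KOH, EtOH–H2O, rt
Reagents that add atoms: none
Why: Claisen–Schmidt aldol condensation of the methyl ketone enolate with the non-enolisable aldehyde, followed by E1cB loss of water, gives the conjugated enone in its thermodynamically favoured E form.

Step 15
Reactants: 25 chalcone
Product: 27 3-hydroxy-5,7-bis(methoxymethoxy)-2-[4,5-bis(methoxymethoxy)-2,3-diprenylphenyl]-8-prenylchromen-4-one, via trans-dihydroflavonol 26 (not isolated)
Conditions: 30% aq H2O2, NaOH, MeOH, 0 °C to rt
Reagents that add atoms: hydrogen peroxide (one oxygen), OO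
Why: Algar–Flynn–Oyamada reaction, in which hydroperoxide oxygenates the enone at Cα while the only free phenolate closes O1–C2 in a 6-endo sense to the dihydroflavonol, alkaline peroxide dehydrogenates this to the flavonol, and the nucleophilic oxidant ignores the electron-rich prenyl alkenes.

Step 16
Reactants: 27 tetra-MOM flavonol
Product: 28 Broussoflavonol G
Conditions: dilute HCl, MeOH, 40 °C, short reaction time
Reagents that add atoms: none
Why: Acid-catalysed acetal exchange with methanol removes all four MOM groups, and mild acid with a short contact time is the usual way to do this on prenylated flavonoids without closing a chroman ring between a prenyl group and its neighbouring phenol.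

Compound list
1 | acetylene | C#C | starting material
2 | prenyl bromide (1-bromo-3-methylbut-2-ene) | CC(C)=CCBr | starting material
3 | ethynediylbis(magnesium bromide) | Br[Mg]C#C[Mg]Br | intermediate
4 | 2,9-dimethyldeca-2,8-dien-5-yne | CC(C)=CCC#CCC=C(C)C | intermediate
5 | (5Z)-2,9-dimethyl-5,6-bis(pinacolatoboryl)deca-2,5,8-triene | CC(C)=CC/C(B1OC(C)(C)C(C)(C)O1)=C(B1OC(C)(C)C(C)(C)O1)\CC=C(C)C | intermediate
6 | 2-bromoprop-2-en-1-ol | OCC(Br)=C | starting material
7 | (2-bromoprop-2-enyloxy)triisopropylsilane | C=C(Br)CO[Si](C(C)C)(C(C)C)C(C)C | intermediate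
8 | (3E)-dienylboronate, boron cis to the methylidene-bearing carbon | CC(C)=CC/C(B1OC(C)(C)C(C)(C)O1)=C(\CC=C(C)C)C(=C)CO[Si](C(C)C)(C(C)C)C(C)C | intermediate
9 | (3Z)-dienyl iodide, iodine cis to the methylidene-bearing carbon | CC(C)=CC/C(I)=C(\CC=C(C)C)C(=C)CO[Si](C(C)C)(C(C)C)C(C)C | intermediate
10 | chromium hexacarbonyl | [Cr].[C-]#[O+].[C-]#[O+].[C-]#[O+].[C-]#[O+].[C-]#[O+].[C-]#[O+] | starting material
11 | dienyllithium, lithium cis to the methylidene-bearing carbon | CC(C)=CC/C([Li])=C(\CC=C(C)C)C(=C)CO[Si](C(C)C)(C(C)C)C(C)C | intermediate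
12 | lithium pentacarbonyl[(2Z)-1-oxido-2,3-diprenyl-4-(triisopropylsilyloxymethyl)penta-2,4-dienylidene]chromate | [Li+].[O-]C(=[Cr](=C=O)(=C=O)(=C=O)(=C=O)=C=O)/C(CC=C(C)C)=C(CC=C(C)C)\C(=C)CO[Si](C(C)C)(C(C)C)C(C)C | intermediate
13 | pentacarbonyl[(2Z)-1-methoxy-2,3-diprenyl-4-(triisopropylsilyloxymethyl)penta-2,4-dienylidene]chromium | COC(=[Cr](=C=O)(=C=O)(=C=O)(=C=O)=C=O)/C(CC=C(C)C)=C(CC=C(C)C)\C(=C)CO[Si](C(C)C)(C(C)C)C(C)C | intermediate
14 | tetracarbonylchromium complex of (3Z)-2-methoxy-3,4-diprenyl-5-(triisopropylsilyloxymethyl)hexa-1,3,5-trien-1-one (π-complex drawn as separate parts) | COC(=C=O)/C(CC=C(C)C)=C(CC=C(C)C)\C(=C)CO[Si](C(C)C)(C(C)C)C(C)C.[Cr].[C-]#[O+].[C-]#[O+].[C-]#[O+].[C-]#[O+] | intermediate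
15 | 2-methoxy-3,4-diprenyl-5-(triisopropylsilyloxymethyl)cyclohexa-2,4-dien-1-one | COC1=C(CC=C(C)C)C(CC=C(C)C)=C(CO[Si](C(C)C)(C(C)C)C(C)C)CC1=O | intermediate
16 | 2-methoxy-3,4-diprenyl-5-(triisopropylsilyloxymethyl)phenol | COc1c(O)cc(CO[Si](C(C)C)(C(C)C)C(C)C)c(CC=C(C)C)c1CC=C(C)C | intermediate
17 | 3,4-diprenyl-5-(triisopropylsilyloxymethyl)cyclohexa-3,5-diene-1,2-dione | O=C1C=C(CO[Si](C(C)C)(C(C)C)C(C)C)C(CC=C(C)C)=C(CC=C(C)C)C1=O | intermediate
18 | 3,4-diprenyl-5-(triisopropylsilyloxymethyl)benzene-1,2-diol | Oc1cc(CO[Si](C(C)C)(C(C)C)C(C)C)c(CC=C(C)C)c(CC=C(C)C)c1O | intermediate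
19 | {[4,5-bis(methoxymethoxy)-2,3-diprenylphenyl]methoxy}triisopropylsilane | COCOc1cc(CO[Si](C(C)C)(C(C)C)C(C)C)c(CC=C(C)C)c(CC=C(C)C)c1OCOC | intermediate
20 | [4,5-bis(methoxymethoxy)-2,3-diprenylphenyl]methanol | COCOc1cc(CO)c(CC=C(C)C)c(CC=C(C)C)c1OCOC | intermediate
21 | 4,5-bis(methoxymethoxy)-2,3-diprenylbenzaldehyde | COCOc1cc(C=O)c(CC=C(C)C)c(CC=C(C)C)c1OCOC | intermediate
22 | 2,4,6-trihydroxyacetophenone | CC(=O)c1c(O)cc(O)cc1O | starting material
23 | 1-(2,4,6-trihydroxy-3-prenylphenyl)ethanone | CC(=O)c1c(O)cc(O)c(CC=C(C)C)c1O | intermediate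
24 | 1-[2-hydroxy-4,6-bis(methoxymethoxy)-3-prenylphenyl]ethanone | CC(=O)c1c(O)c(CC=C(C)C)c(OCOC)cc1OCOC | intermediate
25 | (E)-chalcone from 21 and 24 | COCOc1cc(/C=C/C(=O)c2c(O)c(CC=C(C)C)c(OCOC)cc2OCOC)c(CC=C(C)C)c(CC=C(C)C)c1OCOC | intermediate
26 | trans-3-hydroxy-5,7-bis(methoxymethoxy)-2-[4,5-bis(methoxymethoxy)-2,3-diprenylphenyl]-8-prenylchroman-4-one (racemic, 2R,3R enantiomer drawn) | O=C1c2c(OCOC)cc(OCOC)c(CC=C(C)C)c2O[C@H](c2cc(OCOC)c(OCOC)c(CC=C(C)C)c2CC=C(C)C)[C@H]1O | intermediate
27 | 3-hydroxy-5,7-bis(methoxymethoxy)-2-[4,5-bis(methoxymethoxy)-2,3-diprenylphenyl]-8-prenylchromen-4-one | COCOc1cc(-c2oc3c(CC=C(C)C)c(OCOC)cc(OCOC)c3c(=O)c2O)c(CC=C(C)C)c(CC=C(C)C)c1OCOC | intermediate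
28 | Broussoflavonol G | CC(C)=CCc1c(-c2oc3c(CC=C(C)C)c(O)cc(O)c3c(=O)c2O)cc(O)c(O)c1CC=C(C)C | target

Total step count: 16. Longest linear sequence: 13 steps (1, 2, 4 to 11, 14 to 16).

Steps most likely to fail

Step 7.
- What may go wrong: the crowded, twisted diene may reach the coiled conformation too rarely. The ketene could then be lost by reversion to the carbene, by photoisomerisation about the central alkene, or by cyclisation without carbonyl insertion.
- Fallback: generate the same dienylketene without metal or light. It sets out from dienyllithium 11 (made from 9 as in step 6) and comes back at phenol 16.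
- Addition of 11 to ethyl glyoxylate at −78 °C and an NH4Cl quench should give the α-hydroxy ester F1.
- MeI and Ag2O should give the α-methoxy ester F2, and LiOH should give the 2-methoxy-3,5-dienoic acid F3.
- Ethyl chloroformate and Et3N in THF convert F3 into the mixed anhydride F4. Et3N then eliminates this, as in the usual generation of alkoxyketenes, to the metal-free dienylketene F5.
- F5 closes through dienone 15 by the same electrocyclisation. This is the known benzannulation of 3,5-dienoic acids.
- Excess chloroformate captures the phenol as the aryl ethyl carbonate F6, and K2CO3 in MeOH releases 16.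

Step 15.
- What may go wrong: the MOM ether on the C5 side and the ortho prenyl group of ring B twist the enone. This favours 5-exo closure at Cα (the aurone manifold) and slows conjugate attack of hydroperoxide.
- Fallback: build ring C as a flavone first and oxygenate C3 afterwards. It sets out from aldehyde 21 and acetophenone 24 and comes back at flavonol 27.
- Pinnick oxidation of 21 (NaClO2, NaH2PO4, large excess of 2-methylbut-2-ene) should give the benzoic acid F7.
- EDC and DMAP with 24 should give the aryl ester F8.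
- Baker–Venkataraman rearrangement with LiN(SiMe3)2 should give the 1,3-diketone F9.
- Mild cyclodehydration (NaOAc, AcOH, warm) should give the flavone F10.
- LiN(i-Pr)2 at −78 °C forms the 3-lithioflavone F11, and B(OMe)3 traps it as the C3 dimethyl boronate F12.
- H2O2 oxidises the carbon–boron bond of F12 to the C3 hydroxyl of 27 without touching the prenyl groups.

Step 5.
- What may go wrong: the alkene geometry may erode or invert through an addition–elimination pathway, hypoiodite may attack the prenyl alkenes, and ate-complex formation at the hindered boron may be slow.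
- Fallback: reach the carbene complex from an acyl chloride and a chromium dianion, with neither electrophilic iodine nor the basic dienyllithium of step 6. It sets out from boronate 8 and comes back at carbene complex 13.
- Oxidative methoxycarbonylation (Pd(OAc)2, PPh3, p-benzoquinone, CO, MeOH, rt) proceeds by transmetalation and should keep the geometry, giving the methyl (2Z)-dienoate F13.
- LiOH at 50 °C should give the dienoic acid F14.
- 1-Chloro-N,N,2-trimethylprop-1-en-1-amine should give the acid chloride F15 under neutral conditions.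
- Reduction of Cr(CO)6 10 with KC8 gives dipotassium pentacarbonylchromate F16.
- F16 attacks F15 at −78 °C to give the potassium acylchromate F17, and Me3OBF4 methylates F17 on oxygen to 13.

Further compounds
F1 | step 7 | ethyl (3Z)-2-hydroxy-3,4-diprenyl-5-(triisopropylsilyloxymethyl)hexa-3,5-dienoate (racemic) | CCOC(=O)C(O)/C(CC=C(C)C)=C(CC=C(C)C)\C(=C)CO[Si](C(C)C)(C(C)C)C(C)C
F2 | step 7 | ethyl (3Z)-2-methoxy-3,4-diprenyl-5-(triisopropylsilyloxymethyl)hexa-3,5-dienoate (racemic) | CCOC(=O)C(OC)/C(CC=C(C)C)=C(CC=C(C)C)\C(=C)CO[Si](C(C)C)(C(C)C)C(C)C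
F3 | step 7 | (3Z)-2-methoxy-3,4-diprenyl-5-(triisopropylsilyloxymethyl)hexa-3,5-dienoic acid (racemic) | OC(=O)C(OC)/C(CC=C(C)C)=C(CC=C(C)C)\C(=C)CO[Si](C(C)C)(C(C)C)C(C)C
F4 | step 7 | mixed anhydride of F3 with ethyl hydrogen carbonate | CCOC(=O)OC(=O)C(OC)/C(CC=C(C)C)=C(CC=C(C)C)\C(=C)CO[Si](C(C)C)(C(C)C)C(C)C
F5 | step 7 | (3Z)-2-methoxy-3,4-diprenyl-5-(triisopropylsilyloxymethyl)hexa-1,3,5-trien-1-one (metal-free dienylketene) | COC(=C=O)/C(CC=C(C)C)=C(CC=C(C)C)\C(=C)CO[Si](C(C)C)(C(C)C)C(C)C
F6 | step 7 | ethyl 2-methoxy-3,4-diprenyl-5-(triisopropylsilyloxymethyl)phenyl carbonate | CCOC(=O)Oc1cc(CO[Si](C(C)C)(C(C)C)C(C)C)c(CC=C(C)C)c(CC=C(C)C)c1OC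
F7 | step 15 | 4,5-bis(methoxymethoxy)-2,3-diprenylbenzoic acid | COCOc1cc(C(=O)O)c(CC=C(C)C)c(CC=C(C)C)c1OCOC
F8 | step 15 | 2-acetyl-3,5-bis(methoxymethoxy)-6-prenylphenyl 4,5-bis(methoxymethoxy)-2,3-diprenylbenzoate | CC(=O)c1c(OC(=O)c2cc(OCOC)c(OCOC)c(CC=C(C)C)c2CC=C(C)C)c(CC=C(C)C)c(OCOC)cc1OCOC
F9 | step 15 | 1-[4,5-bis(methoxymethoxy)-2,3-diprenylphenyl]-3-[2-hydroxy-4,6-bis(methoxymethoxy)-3-prenylphenyl]propane-1,3-dione | O=C(CC(=O)c1cc(OCOC)c(OCOC)c(CC=C(C)C)c1CC=C(C)C)c1c(O)c(CC=C(C)C)c(OCOC)cc1OCOC
F10 | step 15 | 5,7-bis(methoxymethoxy)-2-[4,5-bis(methoxymethoxy)-2,3-diprenylphenyl]-8-prenylchromen-4-one | COCOc1cc(-c2cc(=O)c3c(OCOC)cc(OCOC)c(CC=C(C)C)c3o2)c(CC=C(C)C)c(CC=C(C)C)c1OCOC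
F11 | step 15 | 3-lithio derivative of F10 | COCOc1cc(-c2oc3c(CC=C(C)C)c(OCOC)cc(OCOC)c3c(=O)c2[Li])c(CC=C(C)C)c(CC=C(C)C)c1OCOC
F12 | step 15 | dimethyl {5,7-bis(methoxymethoxy)-2-[4,5-bis(methoxymethoxy)-2,3-diprenylphenyl]-4-oxo-8-prenylchromen-3-yl}boronate | COCOc1cc(-c2oc3c(CC=C(C)C)c(OCOC)cc(OCOC)c3c(=O)c2B(OC)OC)c(CC=C(C)C)c(CC=C(C)C)c1OCOC
F13 | step 5 | methyl (2Z)-2,3-diprenyl-4-(triisopropylsilyloxymethyl)penta-2,4-dienoate | COC(=O)/C(CC=C(C)C)=C(CC=C(C)C)\C(=C)CO[Si](C(C)C)(C(C)C)C(C)C
F14 | step 5 | (2Z)-2,3-diprenyl-4-(triisopropylsilyloxymethyl)penta-2,4-dienoic acid | OC(=O)/C(CC=C(C)C)=C(CC=C(C)C)\C(=C)CO[Si](C(C)C)(C(C)C)C(C)C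
F15 | step 5 | (2Z)-2,3-diprenyl-4-(triisopropylsilyloxymethyl)penta-2,4-dienoyl chloride | ClC(=O)/C(CC=C(C)C)=C(CC=C(C)C)\C(=C)CO[Si](C(C)C)(C(C)C)C(C)C
F16 | step 5 | dipotassium pentacarbonylchromate | [K+].[K+].[Cr-2].[C-]#[O+].[C-]#[O+].[C-]#[O+].[C-]#[O+].[C-]#[O+]
F17 | step 5 | potassium pentacarbonyl[(2Z)-1-oxido-2,3-diprenyl-4-(triisopropylsilyloxymethyl)penta-2,4-dienylidene]chromate | [K+].[O-]C(=[Cr](=C=O)(=C=O)(=C=O)(=C=O)=C=O)/C(CC=C(C)C)=C(CC=C(C)C)\C(=C)CO[Si](C(C)C)(C(C)C)C(C)C
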